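## Retrosynthetic overview

1. The target is the bis(3‑methylbut‑2‑enoate) of diol ketone 14; both esters go on in the last step.
2. Ring B (the α‑ketol) is cut at C8–C9 into an aldehyde and a nitrile (reductive ketyl–nitrile coupling). Ring A is cut at C4–C5 and C1–C10 into a 2‑silyloxydiene from pent‑1‑en‑3‑one and a (Z)‑β‑methyl enal (Diels–Alder).
3. Both rings are closed in one flask (step 6): ring A first by cycloaddition, ring B second by samarium‑mediated radical cyclisation, followed in the same flask by ketone reduction and imine hydrolysis.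
4. The dienophile comes from two C5 units: a butenolide‑derived (Z)‑chloro ester and 3‑methylbut‑2‑enenitrile (deconjugative alkylation installs the isopropenyl group).
5. Only the cis ring fusion (C5/C10, from the Z‑alkene) and the absolute sense (catalyst) are set kinetically; C3, C4, C7 and C9 form the all‑equatorial, thermodynamically preferred array. Position labels C1–C15 in the text follow eremophilane numbering.

Assumption: the oxazaborolidine catalyst enantiomer is taken to be the one that delivers the (5R,10S) series; both enantiomers are equally available from proline.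

## Route

Step 1
Reactants: 1 4-methylfuran-2(5H)-one
Product: 3 ethyl (2Z)-4-chloro-3-methylbut-2-enoate, via (2Z)-4-chloro-3-methylbut-2-enoyl chloride 2 (not isolated)
Conditions: SOCl2, ZnCl2 (cat.), 60 °C; then EtOH, 0 °C
Reagents that add atoms: thionyl chloride ClS(Cl)=O; ethanol CCO
Why: Lewis‑acid‑assisted chloride opening of the lactone at its allylic O–CH2 carbon (the SOCl2/ZnCl2 lactone‑to‑chloro‑acyl‑chloride reaction known for γ‑butyrolactone) followed by ethanolysis of the acyl chloride, with the Z geometry inherited from the ring and no stereocentre formed.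

Step 2
Reactants: 3 ethyl (2Z)-4-chloro-3-methylbut-2-enoate; 4 3-methylbut-2-enenitrile
Product: 5 ethyl (2Z)-5-cyano-3,6-dimethylhepta-2,6-dienoate (racemic at C-5)
Conditions: 4, LiN(iPr)2, THF–DMPU, −78 °C; then 3, −78 → −20 °C
Reagents that add atoms: none
Why: Deconjugative α‑alkylation of the lithiated dienyl nitrile (the lavandulyl‑type alkylation) by SN2 at the primary allylic chloride, the β‑methyl group disfavouring conjugate addition; the new centre (later C7) is racemic, which is harmless because it becomes epimerisable next to the ketone and is levelled in step 6.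

Step 3
Reactants: 5 ethyl (2Z)-5-cyano-3,6-dimethylhepta-2,6-dienoate
Product: 6 (4Z)-6-hydroxy-4-methyl-2-(prop-1-en-2-yl)hex-4-enenitrile (racemic)
Conditions: LiBH4, THF, 0 °C → rt
Reagents that add atoms: none
Why: Chemoselective borohydride reduction of the ester (1,2‑addition, the β,β‑disubstituted alkene resists conjugate reduction) that leaves the nitrile and both alkenes untouched and keeps the Z geometry.

Step 4
Reactants: 6 (4Z)-6-hydroxy-4-methyl-2-(prop-1-en-2-yl)hex-4-enenitrile
Product: 7 (4Z)-4-methyl-6-oxo-2-(prop-1-en-2-yl)hex-4-enenitrile (racemic)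
Conditions: MnO2, CH2Cl2, rt
Reagents that add atoms: none
Why: Allylic alcohol oxidation with MnO2 stops at the enal under neutral conditions without E/Z isomerisation (as in nerol to neral) and creates no stereocentre.

Step 5
Reactants: 8 pent-1-en-3-one
Product: 9 (3Z)-3-[(trimethylsilyl)oxy]penta-1,3-diene
Conditions: TMSOTf, Et3N, Et2O, 0 °C
Reagents that add atoms: trimethylsilyl trifluoromethanesulfonate C[Si](C)(C)OS(=O)(=O)C(F)(F)F
Why: Soft enolisation and O‑silylation on the ethyl side of the ketone gives the favoured (Z)‑silyl enol ether, a 2‑silyloxydiene whose methyl group sits "outside" and is therefore reactive in cycloaddition; no stereocentre is formed.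

Step 6
Reactants: 7 (4Z)-4-methyl-6-oxo-2-(prop-1-en-2-yl)hex-4-enenitrile; 9 (3Z)-3-[(trimethylsilyl)oxy]penta-1,3-diene
Product: 14 (1R,3R,4aR,5R,6R,8aS)-1,6-dihydroxy-4a,5-dimethyl-3-(prop-1-en-2-yl)octahydronaphthalen-2(1H)-one, via cycloadduct silyl enol ether aldehyde 10 (not isolated), via keto aldehyde 11 (not isolated), via hydroxy imino ketone 12 (not isolated), via imino diol 13 (not isolated)
Conditions: 1-(2-methylphenyl)-3,3-diphenyltetrahydro-1H,3H-pyrrolo[1,2-c][1,3,2]oxazaborole·Tf2NH (20 mol %, the enantiomer that furnishes (1S,5R,6R)-10), toluene, −78 → −40 °C; MeOH, 0 °C, then volatiles off in vacuo; SmI2 (2.5 equiv), MeOH, THF, dark, 0 °C → rt; SmI2 (3 equiv), hν (visible), rt; aq. AcOH/NaOAc (pH 5), rt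
Reagents that add atoms: water O
Why: Proposed new method: a chiral cationic oxazaborolidine‑catalysed Diels–Alder reaction (closest precedent: catalytic enantioselective Diels–Alder reactions of enals with 2‑silyloxydienes) of the (Z)‑β,β‑disubstituted enal, in which the complexed formyl group and the bulky CH2 arm sit exo so that the diene methyl, the angular methyl and H‑10 end up cis (C4, C5, C10; ring A, cis fusion from the Z‑alkene, absolute sense from the catalyst), is followed in the same flask by acid methanolysis of the silyl enol ether, by aldehyde‑selective SmI2 ketyl–nitrile coupling (6‑exo‑dig radical cyclisation, closest precedent: SmI2 ketone–nitrile cyclisations to α‑hydroxy ketones) through a chair with the chelated O–Sm equatorial (C9; ring B), by photo‑activated SmI2 reduction of the ring‑A ketone while C8 is still masked as the samarium‑bound ketimine (bulky O–Sm equatorial, avoiding the syn‑axial angular methyl; C3), and by buffered imine hydrolysis during which the epimerisable C7 settles equatorial through the enamine tautomer.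

Step 7
Reactants: 14 (1R,3R,4aR,5R,6R,8aS)-1,6-dihydroxy-4a,5-dimethyl-3-(prop-1-en-2-yl)octahydronaphthalen-2(1H)-one; 15 3-methylbut-2-enoyl chloride
Product: 16 (1R,3R,4aR,5R,6R,8aS)-4a,5-dimethyl-2-oxo-3-(prop-1-en-2-yl)decahydronaphthalene-1,6-diyl bis(3-methylbut-2-enoate)
Conditions: 15 (3 equiv), pyridine, 4-(dimethylamino)pyridine (cat.), CH2Cl2, 0 °C → rt
Reagents that add atoms: none
Why: Nucleophilic‑catalysed acylation of both equatorial hydroxyls with the acid chloride under weak‑base conditions that avoid the vinylketene (deconjugation) pathway and do not enolise the β,γ‑unsaturated ketone, so no stereocentre changes.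

## Compound list

1 | 4-methylfuran-2(5H)-one | CC1=CC(=O)OC1 | starting material
2 | (2Z)-4-chloro-3-methylbut-2-enoyl chloride | ClC(=O)/C=C(/C)CCl | intermediate
3 | ethyl (2Z)-4-chloro-3-methylbut-2-enoate | CCOC(=O)/C=C(/C)CCl | intermediate
4 | 3-methylbut-2-enenitrile | CC(C)=CC#N | starting material
5 | ethyl (2Z)-5-cyano-3,6-dimethylhepta-2,6-dienoate (racemic at C-5) | CCOC(=O)/C=C(/C)CC(C#N)C(C)=C | intermediate
6 | (4Z)-6-hydroxy-4-methyl-2-(prop-1-en-2-yl)hex-4-enenitrile (racemic) | OC/C=C(/C)CC(C#N)C(C)=C | intermediate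
7 | (4Z)-4-methyl-6-oxo-2-(prop-1-en-2-yl)hex-4-enenitrile (racemic) | O=C/C=C(/C)CC(C#N)C(C)=C | intermediate
8 | pent-1-en-3-one | C=CC(=O)CC | starting material
9 | (3Z)-3-[(trimethylsilyl)oxy]penta-1,3-diene | C=C/C(=C/C)O[Si](C)(C)C | intermediate
10 | (1S,5R,6R)-6-(2-cyano-3-methylbut-3-en-1-yl)-5,6-dimethyl-4-[(trimethylsilyl)oxy]cyclohex-3-ene-1-carbaldehyde (both epimers at the cyano-bearing carbon) | C=C(C)C(C#N)C[C@@]1(C)[C@H](CC=C(O[Si](C)(C)C)[C@@H]1C)C=O | intermediate
11 | (1S,2S,3R)-2-(2-cyano-3-methylbut-3-en-1-yl)-2,3-dimethyl-4-oxocyclohexane-1-carbaldehyde (both epimers at the cyano-bearing carbon) | C=C(C)C(C#N)C[C@@]1(C)[C@H](CCC(=O)[C@@H]1C)C=O | intermediate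
12 | (1R,4aS,5R,8aS)-5-hydroxy-6-imino-1,8a-dimethyl-7-(prop-1-en-2-yl)octahydronaphthalen-2(1H)-one (both C-7 epimers) | C=C(C)C1C[C@@]2(C)[C@H](CCC(=O)[C@@H]2C)[C@@H](O)C1=N | intermediate
13 | (1R,4aR,5R,6R,8aS)-2-imino-4a,5-dimethyl-3-(prop-1-en-2-yl)decahydronaphthalene-1,6-diol (both C-3 epimers) | C=C(C)C1C[C@@]2(C)[C@H](CC[C@@H](O)[C@@H]2C)[C@@H](O)C1=N | intermediate
14 | (1R,3R,4aR,5R,6R,8aS)-1,6-dihydroxy-4a,5-dimethyl-3-(prop-1-en-2-yl)octahydronaphthalen-2(1H)-one | C=C(C)[C@H]1C[C@@]2(C)[C@H](CC[C@@H](O)[C@@H]2C)[C@@H](O)C1=O | intermediate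
15 | 3-methylbut-2-enoyl chloride | CC(C)=CC(Cl)=O | starting material
16 | (1R,3R,4aR,5R,6R,8aS)-4a,5-dimethyl-2-oxo-3-(prop-1-en-2-yl)decahydronaphthalene-1,6-diyl bis(3-methylbut-2-enoate) | C=C(C)[C@H]1C[C@@]2(C)[C@H](CC[C@@H](OC(=O)C=C(C)C)[C@@H]2C)[C@@H](OC(=O)C=C(C)C)C1=O | target

## Step count and risks

Total steps: 7. Longest linear sequence: 6 (steps 1, 2, 3, 4, 6, 7); step 5 is a one‑step side branch.

Most likely to fail, in this order: step 6, step 2, step 7.

Step 6 is the main risk. The enal is β,β‑disubstituted and hindered, so the catalytic cycloaddition may not turn over or may give poor enantioselectivity; the Z‑enal could isomerise; the exo preference, the aldehyde (rather than ketone) ketyl–nitrile coupling and the in‑flask reduction are all extensions of known chemistry. If the catalytic cycloaddition fails, the same bonds are made under auxiliary control. Enal 7 is condensed with the appropriate enantiomer of anti-pentane-2,4-diol (pyridinium p‑toluenesulfonate, MgSO4, benzene) to the C2‑symmetric acetal (4Z)-5-(trans-4,6-dimethyl-1,3-dioxan-2-yl)-4-methyl-2-(prop-1-en-2-yl)pent-4-enenitrile F1. TMSOTf (10 mol %, CH2Cl2, −78 °C) ionises F1 to a vinyl oxocarbenium ion, a much stronger dienophile than the enal, which adds diene 9 in a cationic (Gassman‑type) Diels–Alder reaction to give 2-[(1S,5R,6R)-6-(2-cyano-3-methylbut-3-en-1-yl)-5,6-dimethyl-4-[(trimethylsilyl)oxy]cyclohex-3-en-1-yl]-trans-4,6-dimethyl-1,3-dioxane F2. Aqueous oxalic acid on silica cleaves the silyl enol ether and the acetal and returns keto aldehyde 11, which is then taken through the samarium stages of step 6 as a separate operation to 14. The face of the cycloaddition is chosen by the diol enantiomer. This fallback sets out from 7 and 9 and rejoins the route at 11.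

Step 2 can fail if the hard lithiated nitrile attacks the ester or adds to the β‑carbon of 3 (followed by ring closure to a cyclopropane), or if it alkylates at the γ‑carbon. The fallback uses a softer nucleophile. Commercial ethyl 2-cyano-3-methylbut-2-enoate is deprotonated at a γ‑methyl group with NaH (THF, 0 °C) and alkylated at the α‑carbon by 3 to give diethyl (4Z)-2-cyano-4-methyl-2-(prop-1-en-2-yl)hex-4-enedioate F3. Krapcho dealkoxycarbonylation of the doubly activated ester (LiCl, wet DMSO, 120 °C), with α‑protonation of the nitrile anion, then gives 5. This fallback sets out from 3 and rejoins the route at 5.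

Step 7 can fail if the acyl chloride deconjugates through its vinylketene (giving 3‑methylbut‑3‑enoates) or if the base moves the isopropenyl double bond into conjugation. The fallback builds the unsaturated esters on the molecule. Diol 14 is esterified with (diethoxyphosphoryl)acetic acid (N,N'‑dicyclohexylcarbodiimide, 4‑(dimethylamino)pyridine, CH2Cl2) to (1R,3R,4aR,5R,6R,8aS)-4a,5-dimethyl-2-oxo-3-(prop-1-en-2-yl)decahydronaphthalene-1,6-diyl bis[(diethoxyphosphoryl)acetate] F4. A Horner–Wadsworth–Emmons reaction of F4 with excess acetone (NaH, THF, 0 °C) then converts both phosphonoacetates into 3‑methylbut‑2‑enoates and gives 16. This fallback sets out from 14 and rejoins the route at 16.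

## Further compounds

F1 | step 6 | (4Z)-5-(trans-4,6-dimethyl-1,3-dioxan-2-yl)-4-methyl-2-(prop-1-en-2-yl)pent-4-enenitrile (from one diol enantiomer; auxiliary stereocentres left unspecified in the SMILES of F1 and F2) | CC1CC(C)OC(O1)/C=C(/C)CC(C#N)C(C)=C
F2 | step 6 | 2-[(1S,5R,6R)-6-(2-cyano-3-methylbut-3-en-1-yl)-5,6-dimethyl-4-[(trimethylsilyl)oxy]cyclohex-3-en-1-yl]-trans-4,6-dimethyl-1,3-dioxane | C=C(C)C(C#N)C[C@@]1(C)[C@H](CC=C(O[Si](C)(C)C)[C@@H]1C)C1OC(C)CC(C)O1
F3 | step 2 | diethyl (4Z)-2-cyano-4-methyl-2-(prop-1-en-2-yl)hex-4-enedioate | CCOC(=O)/C=C(/C)CC(C#N)(C(=O)OCC)C(C)=C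
F4 | step 7 | (1R,3R,4aR,5R,6R,8aS)-4a,5-dimethyl-2-oxo-3-(prop-1-en-2-yl)decahydronaphthalene-1,6-diyl bis[(diethoxyphosphoryl)acetate] | C=C(C)[C@H]1C[C@@]2(C)[C@H](CC[C@@H](OC(=O)CP(=O)(OCC)OCC)[C@@H]2C)[C@@H](OC(=O)CP(=O)(OCC)OCC)C1=O
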